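**Plan**

- Retrosynthesis: the C3–OH bond is traced back to a C3–I bond. The O1–C2 bond is then cut together with C3–I to give an acyclic 1-(pentamethoxyphenyl)-3-arylpropynone. The C4–C3 bond is cut last, to pentamethoxybenzaldehyde and a ring B arylacetylene.
- Forward: the ring A piece (from 3,4,5-trimethoxyphenol) and the ring B piece (from 3-hydroxy-4,5-dimethoxybenzaldehyde) are made separately and joined by acetylide addition and oxidation. Ring C is the only ring closed, by iodocyclisation. Iodine is then exchanged for hydroxyl, and the 5-O-methyl and 3'-O-benzyl groups are removed together.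
- Enabling feature: C4a lies between C5 and C8a, both oxygen-bearing, inside the five contiguous oxygenated carbons of ring A. A mirror-symmetric pentamethoxyphenyl ketone can therefore supply O1 from either ortho methoxy group, while C3 takes up iodine as the placeholder for the 3-hydroxyl.
- Stereochemistry: the target has no stereocentre. The carbinol carbon of 13 is formed racemic and is erased by the oxidation in step 8.

Key step: step 9

Remark: pentamethoxybenzene and 1,2,3,5-tetramethoxybenzene are taken as not dependably purchasable, so ring A is built from 3,4,5-trimethoxyphenol.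

**Route**

Step 1
Reactants: 1 3,4,5-trimethoxyphenol
Product: 2 1,2,3,5-tetramethoxybenzene
Conditions: MeI, K2CO3, acetone, reflux
Reagents that add atoms: iodomethane, CI
Why: Williamson O-methylation of the phenoxide by SN2 attack on iodomethane should cap the only free hydroxyl cleanly.

Step 2
Reactants: 2 1,2,3,5-tetramethoxybenzene
Product: 5 2,3,4,6-tetramethoxyphenol, via aryllithium 3 (not isolated), via dimethyl arylboronate 4 (not isolated)
Conditions: n-BuLi, THF, 0 °C to rt; B(OMe)3, −78 °C to rt; AcOH, 30% aq. H2O2, 0 °C to rt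
Reagents that add atoms: hydrogen peroxide, OO
Why: Directed ortho-lithiation at a ring position flanked by two methoxy groups (the two open positions are equivalent), borate trapping and peroxide oxidation with 1,2-shift of the aryl group from boron to oxygen is the standard lithiation–borylation–oxidation route to a phenol.

Step 3
Reactants: 5 2,3,4,6-tetramethoxyphenol
Product: 6 pentamethoxybenzene
Conditions: MeI, K2CO3, DMF, 50 °C
Reagents that add atoms: iodomethane, CI
Why: Williamson O-methylation of the hindered but acidic phenol should proceed in a polar aprotic solvent and completes the symmetric pentamethoxy ring.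

Step 4
Reactants: 6 pentamethoxybenzene
Product: 8 2,3,4,5,6-pentamethoxybenzaldehyde, via pentamethoxyphenyllithium 7 (not isolated)
Conditions: n-BuLi, TMEDA, THF, 0 °C; DMF, 0 °C to rt; H2O
Reagents that add atoms: N,N-dimethylformamide, CN(C)C=O
Why: Directed ortho-lithiation of the single ring hydrogen, which sits between two methoxy groups, followed by Bouveault formylation with DMF should give the aldehyde without any regiochemical choice.

Step 5
Reactants: 9 3-hydroxy-4,5-dimethoxybenzaldehyde
Product: 10 3-(benzyloxy)-4,5-dimethoxybenzaldehyde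
Conditions: BnBr, K2CO3, DMF, rt
Reagents that add atoms: benzyl bromide, BrCc1ccccc1
Why: Williamson benzylation masks the future 3'-hydroxyl as an ether that tolerates organolithium reagents, MnO2, ICl and Grignard reagents and can be removed at the end by a Lewis acid.

Step 6
Reactants: 10 3-(benzyloxy)-4,5-dimethoxybenzaldehyde
Product: 11 1-(benzyloxy)-5-ethynyl-2,3-dimethoxybenzene
Conditions: dimethyl (1-diazo-2-oxopropyl)phosphonate, K2CO3, MeOH/THF, rt
Reagents that add atoms: dimethyl (1-diazo-2-oxopropyl)phosphonate, CC(=O)C(=[N+]=[N-])P(=O)(OC)OC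
Why: Seyferth–Gilbert homologation in its Ohira–Bestmann form converts an aryl aldehyde into the terminal alkyne in one operation under mild carbonate conditions that leave the ethers untouched.

Step 7
Reactants: 11 1-(benzyloxy)-5-ethynyl-2,3-dimethoxybenzene; 8 2,3,4,5,6-pentamethoxybenzaldehyde
Product: 13 3-[3-(benzyloxy)-4,5-dimethoxyphenyl]-1-(2,3,4,5,6-pentamethoxyphenyl)prop-2-yn-1-ol (racemic), via lithium acetylide 12 (not isolated)
Conditions: 11, n-BuLi, THF, −78 °C; then 8, −78 to 0 °C; H2O
Reagents that add atoms: none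
Why: 1,2-Addition of a lithium acetylide to an aryl aldehyde is dependable even with two ortho methoxy groups, and the new carbinol stereocentre is formed as a racemate that is removed in step 8.

Step 8
Reactants: 13 3-[3-(benzyloxy)-4,5-dimethoxyphenyl]-1-(2,3,4,5,6-pentamethoxyphenyl)prop-2-yn-1-ol
Product: 14 3-[3-(benzyloxy)-4,5-dimethoxyphenyl]-1-(2,3,4,5,6-pentamethoxyphenyl)prop-2-yn-1-one
Conditions: MnO2 (activated, excess), CH2Cl2, rt
Reagents that add atoms: none
Why: MnO2 oxidation is selective for benzylic and propargylic alcohols and should give the ynone under neutral conditions that spare the acid-sensitive, electron-rich carbinol from ionisation.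

Step 9
Reactants: 14 3-[3-(benzyloxy)-4,5-dimethoxyphenyl]-1-(2,3,4,5,6-pentamethoxyphenyl)prop-2-yn-1-one
Product: 16 2-[3-(benzyloxy)-4,5-dimethoxyphenyl]-3-iodo-5,6,7,8-tetramethoxy-4H-chromen-4-one, via methyloxonium chloride 15 (not isolated)
Conditions: ICl (1.2 equiv), CH2Cl2, −78 °C; aq. Na2S2O3
Reagents that add atoms: iodine monochloride, ClI
Why: ICl activates the alkyne of 14 as an iodine-bridged cation, the oxygen of an ortho methoxy group attacks the alkyne carbon that carries ring B anti to iodine to give oxonium ion 15, and chloride then removes the methyl group by SN2 as chloromethane, so the O1–C2 and C3–I bonds are made in one operation. The closest known reaction type is the iodine monochloride-induced iodocyclisation of ortho-methoxyaryl alkynyl ketones to 3-iodochromones. Ring C closes in the 6-endo-dig mode. No stereocentre is created. The step needs 6-endo closure in preference to 5-exo closure, attack on the alkyne in preference to iodination of ring B, and no choice between the two ortho oxygens. The first is secured by the ring B-stabilised positive charge at the carbon β to the carbonyl (the future C2), the second by the fast intramolecular pathway at −78 °C on a ring B that is deactivated by conjugation with the ynone while ring A has no free position, and the third by the mirror symmetry of the pentamethoxyphenyl group.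

Step 10
Reactants: 16 2-[3-(benzyloxy)-4,5-dimethoxyphenyl]-3-iodo-5,6,7,8-tetramethoxy-4H-chromen-4-one
Product: 19 2-[3-(benzyloxy)-4,5-dimethoxyphenyl]-3-hydroxy-5,6,7,8-tetramethoxy-4H-chromen-4-one, via C3-magnesiated flavone 17 (not isolated), via C3 dimethyl boronate 18 (not isolated)
Conditions: i-PrMgCl·LiCl, THF, −60 °C; B(OMe)3, −60 to 0 °C; AcOH, 30% aq. H2O2, 0 °C to rt
Reagents that add atoms: hydrogen peroxide, OO
Why: Iodine–magnesium exchange on the electron-poor alkenyl iodide should be fast at low temperature and outrun attack on the vinylogous ester carbonyl, and borate trapping followed by peroxide oxidation with migration of C3 from boron to oxygen is the standard halogen–metal exchange, borylation and oxidation sequence, matching the known hydroxylation of C3-metalated flavones through their borates.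

Step 11
Reactants: 19 2-[3-(benzyloxy)-4,5-dimethoxyphenyl]-3-hydroxy-5,6,7,8-tetramethoxy-4H-chromen-4-one
Product: 20 3-demethyldigicitrin, 3,5-dihydroxy-2-(3-hydroxy-4,5-dimethoxyphenyl)-6,7,8-trimethoxy-4H-chromen-4-one
Conditions: BCl3, pentamethylbenzene, CH2Cl2, −78 to 0 °C; H2O
Reagents that add atoms: none
Why: BCl3 bound to the C4 carbonyl cleaves the peri 5-methyl ether through a six-membered chelate (chelation-controlled O-demethylation) and also cleaves the aryl benzyl ether, with pentamethylbenzene capturing the benzyl cation, while the unchelated methyl ethers should survive at or below 0 °C.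

**Compound list**

1 | 3,4,5-trimethoxyphenol | COc1cc(O)cc(OC)c1OC | starting material
2 | 1,2,3,5-tetramethoxybenzene | COc1cc(OC)c(OC)c(OC)c1 | intermediate
3 | (2,3,4,6-tetramethoxyphenyl)lithium | [Li]c1c(OC)cc(OC)c(OC)c1OC | intermediate
4 | dimethyl (2,3,4,6-tetramethoxyphenyl)boronate | COB(OC)c1c(OC)cc(OC)c(OC)c1OC | intermediate
5 | 2,3,4,6-tetramethoxyphenol | COc1cc(OC)c(OC)c(OC)c1O | intermediate
6 | pentamethoxybenzene | COc1cc(OC)c(OC)c(OC)c1OC | intermediate
7 | (pentamethoxyphenyl)lithium | [Li]c1c(OC)c(OC)c(OC)c(OC)c1OC | intermediate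
8 | 2,3,4,5,6-pentamethoxybenzaldehyde | COc1c(OC)c(OC)c(C=O)c(OC)c1OC | intermediate
9 | 3-hydroxy-4,5-dimethoxybenzaldehyde | COc1cc(C=O)cc(O)c1OC | starting material
10 | 3-(benzyloxy)-4,5-dimethoxybenzaldehyde | COc1cc(C=O)cc(OCc2ccccc2)c1OC | intermediate
11 | 1-(benzyloxy)-5-ethynyl-2,3-dimethoxybenzene | COc1cc(C#C)cc(OCc2ccccc2)c1OC | intermediate
12 | {[3-(benzyloxy)-4,5-dimethoxyphenyl]ethynyl}lithium | COc1cc(C#C[Li])cc(OCc2ccccc2)c1OC | intermediate
13 | 3-[3-(benzyloxy)-4,5-dimethoxyphenyl]-1-(2,3,4,5,6-pentamethoxyphenyl)prop-2-yn-1-ol (racemic) | COc1c(OC)c(OC)c(C(O)C#Cc2cc(OC)c(OC)c(OCc3ccccc3)c2)c(OC)c1OC | intermediate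
14 | 3-[3-(benzyloxy)-4,5-dimethoxyphenyl]-1-(2,3,4,5,6-pentamethoxyphenyl)prop-2-yn-1-one | COc1c(OC)c(OC)c(C(=O)C#Cc2cc(OC)c(OC)c(OCc3ccccc3)c2)c(OC)c1OC | intermediate
15 | 2-[3-(benzyloxy)-4,5-dimethoxyphenyl]-3-iodo-5,6,7,8-tetramethoxy-1-methyl-4-oxo-4H-chromen-1-ium chloride | C[O+]1c2c(OC)c(OC)c(OC)c(OC)c2C(=O)C(I)=C1c1cc(OC)c(OC)c(OCc2ccccc2)c1.[Cl-] | intermediate
16 | 2-[3-(benzyloxy)-4,5-dimethoxyphenyl]-3-iodo-5,6,7,8-tetramethoxy-4H-chromen-4-one | COc1cc(-c2oc3c(OC)c(OC)c(OC)c(OC)c3c(=O)c2I)cc(OCc2ccccc2)c1OC | intermediate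
17 | {2-[3-(benzyloxy)-4,5-dimethoxyphenyl]-5,6,7,8-tetramethoxy-4-oxo-4H-chromen-3-yl}magnesium chloride | COc1cc(-c2oc3c(OC)c(OC)c(OC)c(OC)c3c(=O)c2[Mg]Cl)cc(OCc2ccccc2)c1OC | intermediate
18 | dimethyl {2-[3-(benzyloxy)-4,5-dimethoxyphenyl]-5,6,7,8-tetramethoxy-4-oxo-4H-chromen-3-yl}boronate | COc1cc(-c2oc3c(OC)c(OC)c(OC)c(OC)c3c(=O)c2B(OC)OC)cc(OCc2ccccc2)c1OC | intermediate
19 | 2-[3-(benzyloxy)-4,5-dimethoxyphenyl]-3-hydroxy-5,6,7,8-tetramethoxy-4H-chromen-4-one | COc1cc(-c2oc3c(OC)c(OC)c(OC)c(OC)c3c(=O)c2O)cc(OCc2ccccc2)c1OC | intermediate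
20 | 3-demethyldigicitrin, 3,5-dihydroxy-2-(3-hydroxy-4,5-dimethoxyphenyl)-6,7,8-trimethoxy-4H-chromen-4-one | COc1cc(-c2oc3c(OC)c(OC)c(OC)c(O)c3c(=O)c2O)cc(O)c1OC | target

**Step count**

Total: 11 steps. Longest linear sequence: 9 steps (steps 1, 2, 3, 4, 7, 8, 9, 10, 11).

**Steps most likely to fail**

Step 10. The C3-magnesiated flavone may open by β-elimination of the ring oxygen, may be protonated before it meets the borate, or the Grignard reagent may add to the C4 carbonyl. Each of these would lower the conversion of iodide into hydroxyl. The fallback sets out from 16 and avoids any C3 carbanion. Copper-catalysed Ullmann-type C–O coupling of the alkenyl iodide with benzyl alcohol (CuI (copper monoiodide), 3,4,7,8-tetramethyl-1,10-phenanthroline, Cs2CO3, toluene, 90 °C) should give 3-(benzyloxy)-2-[3-(benzyloxy)-4,5-dimethoxyphenyl]-5,6,7,8-tetramethoxy-4H-chromen-4-one F1. Treatment of F1 with BCl3 and pentamethylbenzene as in step 11 should then cleave both benzyl ethers and the 5-methyl ether. The fallback comes back to the route at 20.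

Step 9. Electrophilic iodination of the electron-rich ring B, simple addition of ICl across the alkyne, or 5-exo closure may compete with the 6-endo ring closure. The fallback sets out from 6 and 10 and closes ring C without an electrophilic iodine reagent. Friedel–Crafts acetylation of 6 (AcCl, AlCl3, CH2Cl2, 0 °C to rt), with chelation-driven loss of one ortho methyl group, should give 1-(2-hydroxy-3,4,5,6-tetramethoxyphenyl)ethan-1-one F2. Claisen–Schmidt condensation of F2 with 10 (KOH, EtOH, rt) should give (E)-3-[3-(benzyloxy)-4,5-dimethoxyphenyl]-1-(2-hydroxy-3,4,5,6-tetramethoxyphenyl)prop-2-en-1-one F3. Oxidative cyclisation with catalytic I2 in DMSO at 120 °C should give 2-[3-(benzyloxy)-4,5-dimethoxyphenyl]-5,6,7,8-tetramethoxy-4H-chromen-4-one F4. C3 lithiation of F4 with LiN(i-Pr)2 (LDA) in THF at −78 °C, trapping with B(OMe)3 and oxidation with AcOH and H2O2 should install the 3-hydroxyl. The fallback comes back to the route at 19.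

Step 11. Further methyl ethers may be lost (the 6-methoxy group next to the freed 5-oxygen, or the 4'-methoxy group next to the freed 3'-oxygen), ring B may be benzylated, or the 5-O-demethylation may stall because boron is held at the 3-oxygen. The fallback sets out from 19 and separates the two cleavages. Hydrogenolysis (H2, Pd/C, EtOAc/THF, rt) should give 3-hydroxy-2-(3-hydroxy-4,5-dimethoxyphenyl)-5,6,7,8-tetramethoxy-4H-chromen-4-one F5. Brønsted acid demethylation of F5 (concentrated aqueous HCl in EtOH, reflux), which is selective for the methyl ether hydrogen-bonded to the C4 carbonyl, should then free the 5-hydroxyl. The fallback comes back to the route at 20.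

**Further compounds**

F1 | step 10 | 3-(benzyloxy)-2-[3-(benzyloxy)-4,5-dimethoxyphenyl]-5,6,7,8-tetramethoxy-4H-chromen-4-one | COc1cc(-c2oc3c(OC)c(OC)c(OC)c(OC)c3c(=O)c2OCc2ccccc2)cc(OCc2ccccc2)c1OC
F2 | step 9 | 1-(2-hydroxy-3,4,5,6-tetramethoxyphenyl)ethan-1-one | CC(=O)c1c(O)c(OC)c(OC)c(OC)c1OC
F3 | step 9 | (E)-3-[3-(benzyloxy)-4,5-dimethoxyphenyl]-1-(2-hydroxy-3,4,5,6-tetramethoxyphenyl)prop-2-en-1-one | COc1cc(/C=C/C(=O)c2c(O)c(OC)c(OC)c(OC)c2OC)cc(OCc2ccccc2)c1OC
F4 | step 9 | 2-[3-(benzyloxy)-4,5-dimethoxyphenyl]-5,6,7,8-tetramethoxy-4H-chromen-4-one | COc1cc(-c2cc(=O)c3c(OC)c(OC)c(OC)c(OC)c3o2)cc(OCc2ccccc2)c1OC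
F5 | step 11 | 3-hydroxy-2-(3-hydroxy-4,5-dimethoxyphenyl)-5,6,7,8-tetramethoxy-4H-chromen-4-one | COc1cc(-c2oc3c(OC)c(OC)c(OC)c(OC)c3c(=O)c2O)cc(O)c1OC
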